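**Assumption:** the stereocentre is read as (S), i.e. the target is 1‑O‑acetyl‑2‑O‑acyl‑sn‑glycerol, with (E)‑3‑methyl‑5‑(2,6,6‑trimethylcyclohex‑1‑en‑1‑yl)pent‑2‑enoic acid as the acyl part. PMB = 4‑methoxybenzyl.

## Retrosynthetic overview

1. Target 16 ⇒ PMB ether 15 (sn‑3 OH unmasked last) ⇒ ester disconnection into acid 9 and alcohol 14.
2. Alcohol 14 ⇒ (S)‑solketal 10 (chiral pool: PMB ether, acetonide removal, primary‑selective acetylation); the stereocentre is bought, never touched.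
3. Acid 9 ⇒ methyl ester 7 ⇒ (Z)‑enol phosphate 6 (methyl introduced with retention, fixing the E alkene) ⇒ β‑keto ester 4.
4. Key C–C bond: C1–C2 of the acid, by intermolecular crossed Claisen condensation of dihydro‑β‑ionone 1 with dimethyl carbonate 2.
5. Rings: none is formed; the trimethylcyclohexene ring arrives intact in 1.

## Route

Step 1
Reactants: 1 4‑(2,6,6‑trimethylcyclohex‑1‑en‑1‑yl)butan‑2‑one (dihydro‑β‑ionone); 2 dimethyl carbonate
Product: 4 methyl 3‑oxo‑5‑(2,6,6‑trimethylcyclohex‑1‑en‑1‑yl)pentanoate, via potassium enolate 3 (not isolated)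
Conditions: KH (2.5 equiv, oil‑free), 2 (4 equiv), THF, reflux, slow addition of 1; then 1 M HCl, 0 °C
Reagents that add atoms: none
Why: Crossed Claisen condensation: the ketone enolate is C‑acylated by non‑enolisable dimethyl carbonate, and the reversible acylation funnels to the methyl‑side product because its less substituted, doubly stabilised enolate 3 is the thermodynamic sink; no stereocentre is formed.

Step 2
Reactants: 4 methyl 3‑oxo‑5‑(2,6,6‑trimethylcyclohex‑1‑en‑1‑yl)pentanoate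
Product: 6 methyl (Z)‑3‑[(diethoxyphosphoryl)oxy]‑5‑(2,6,6‑trimethylcyclohex‑1‑en‑1‑yl)pent‑2‑enoate, via sodium enolate 5 (not isolated)
Conditions: NaH (1.1 equiv), Et2O, 0 °C; then ClP(O)(OEt)2, 0 °C → rt
Reagents that add atoms: diethyl chlorophosphate, CCOP(=O)(Cl)OCC
Why: O‑phosphorylation of a β‑keto ester enolate: in ether the sodium enolate is a tight chelate of (Z) geometry and the hard chlorophosphate traps it on oxygen, so the (Z)‑enol phosphate is formed.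

Step 3
Reactants: 6 methyl (Z)‑3‑[(diethoxyphosphoryl)oxy]‑5‑(2,6,6‑trimethylcyclohex‑1‑en‑1‑yl)pent‑2‑enoate
Product: 7 methyl (E)‑3‑methyl‑5‑(2,6,6‑trimethylcyclohex‑1‑en‑1‑yl)pent‑2‑enoate
Conditions: Me2CuLi (2.5 equiv, from CuI + 2 MeLi), Et2O, −78 → −45 °C; quench sat. aq. NH4Cl at −45 °C
Reagents that add atoms: lithium dimethylcuprate, Me2CuLi, [Li+].C[Cu-]C (made from methyllithium, C[Li], and CuI)
Why: Weiler‑type cuprate coupling of an enol phosphate (conjugate addition–elimination) replaces the phosphate by methyl with retention of alkene geometry, so methyl ends cis to the ester and the alkene is E.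

Step 4
Reactants: 7 methyl (E)‑3‑methyl‑5‑(2,6,6‑trimethylcyclohex‑1‑en‑1‑yl)pent‑2‑enoate
Product: 9 (E)‑3‑methyl‑5‑(2,6,6‑trimethylcyclohex‑1‑en‑1‑yl)pent‑2‑enoic acid, via sodium carboxylate 8 (not isolated)
Conditions: 2 M aq. NaOH, MeOH/THF, 50 °C; then 1 M HCl to pH 3, 0 °C
Reagents that add atoms: sodium hydroxide, NaOH, [Na+].[OH-]
Why: Saponification (acyl‑oxygen ester hydrolysis) is faster than γ‑deprotonation under aqueous hydroxide, so the E‑trisubstituted alkene is kept.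

Step 5
Reactants: 10 (S)‑(2,2‑dimethyl‑1,3‑dioxolan‑4‑yl)methanol ((S)‑solketal, 1,2‑O‑isopropylidene‑sn‑glycerol)
Product: 12 (S)‑4‑{[(4‑methoxybenzyl)oxy]methyl}‑2,2‑dimethyl‑1,3‑dioxolane, via sodium alkoxide 11 (not isolated)
Conditions: NaH, DMF, 0 °C; then PMBCl, Bu4NI (cat.), 0 °C → rt
Reagents that add atoms: 4‑methoxybenzyl chloride (PMBCl), COc1ccc(CCl)cc1
Why: Williamson ether synthesis on the primary alkoxide; the stereocentre is not involved.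

Step 6
Reactants: 12 (S)‑4‑{[(4‑methoxybenzyl)oxy]methyl}‑2,2‑dimethyl‑1,3‑dioxolane
Product: 13 (R)‑3‑[(4‑methoxybenzyl)oxy]propane‑1,2‑diol (3‑O‑PMB‑sn‑glycerol)
Conditions: AcOH/H2O 4:1, 40 °C; toluene azeotrope
Reagents that add atoms: none
Why: Acid‑catalysed acetal hydrolysis cleaves only the acetal C–O bonds, so the configuration is retained (the descriptor changes by CIP priority only), and the PMB ether survives aqueous acetic acid.

Step 7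
Reactants: 13 (R)‑3‑[(4‑methoxybenzyl)oxy]propane‑1,2‑diol
Product: 14 (S)‑2‑hydroxy‑3‑[(4‑methoxybenzyl)oxy]propyl acetate (1‑O‑acetyl‑3‑O‑PMB‑sn‑glycerol)
Conditions: AcCl (1.05 equiv), 2,4,6‑collidine (2 equiv), CH2Cl2, −78 °C
Reagents that add atoms: acetyl chloride, CC(=O)Cl
Why: Kinetically controlled selective O‑acylation: with acetyl chloride and a hindered pyridine base at −78 °C the primary hydroxyl reacts much faster than the secondary one.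

Step 8
Reactants: 14 (S)‑2‑hydroxy‑3‑[(4‑methoxybenzyl)oxy]propyl acetate; 9 (E)‑3‑methyl‑5‑(2,6,6‑trimethylcyclohex‑1‑en‑1‑yl)pent‑2‑enoic acid
Product: 15 (S)‑1‑acetoxy‑3‑[(4‑methoxybenzyl)oxy]propan‑2‑yl (E)‑3‑methyl‑5‑(2,6,6‑trimethylcyclohex‑1‑en‑1‑yl)pent‑2‑enoate
Conditions: 9 (1.2 equiv), EDC·HCl (1.5 equiv), DMAP (0.3 equiv), CH2Cl2, 0 °C → rt
Reagents that add atoms: none
Why: Steglich esterification acylates the secondary hydroxyl through the carbodiimide‑activated acid and the acylpyridinium ion; the C–O bond at the stereocentre is not broken, so the configuration is retained.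

Step 9
Reactants: 15 (S)‑1‑acetoxy‑3‑[(4‑methoxybenzyl)oxy]propan‑2‑yl (E)‑3‑methyl‑5‑(2,6,6‑trimethylcyclohex‑1‑en‑1‑yl)pent‑2‑enoate
Product: 16 (S)‑1‑acetoxy‑3‑hydroxypropan‑2‑yl (E)‑3‑methyl‑5‑(2,6,6‑trimethylcyclohex‑1‑en‑1‑yl)pent‑2‑enoate (target)
Conditions: DDQ (1.3 equiv), CH2Cl2/pH 7 phosphate buffer 10:1, 0 °C, 1–2 h; fast chromatography on boric‑acid‑doped silica, store cold
Reagents that add atoms: none
Why: Oxidative PMB ether cleavage by DDQ (benzylic hydride abstraction, then hydrolysis of the oxocarbenium ion) runs near neutral pH, which leaves both esters and the alkenes intact and suppresses 2→3 acyl migration.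

## Compound list

1 | 4‑(2,6,6‑trimethylcyclohex‑1‑en‑1‑yl)butan‑2‑one (dihydro‑β‑ionone) | CC(=O)CCC1=C(C)CCCC1(C)C | starting material
2 | dimethyl carbonate | COC(=O)OC | starting material
3 | potassium (Z)‑1‑methoxy‑1‑oxo‑5‑(2,6,6‑trimethylcyclohex‑1‑en‑1‑yl)pent‑2‑en‑3‑olate (potassium enolate of 4, drawn as the chelated form) | [K+].COC(=O)/C=C(\[O-])CCC1=C(C)CCCC1(C)C | intermediate
4 | methyl 3‑oxo‑5‑(2,6,6‑trimethylcyclohex‑1‑en‑1‑yl)pentanoate | COC(=O)CC(=O)CCC1=C(C)CCCC1(C)C | intermediate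
5 | sodium (Z)‑1‑methoxy‑1‑oxo‑5‑(2,6,6‑trimethylcyclohex‑1‑en‑1‑yl)pent‑2‑en‑3‑olate (chelated sodium enolate of 4) | [Na+].COC(=O)/C=C(\[O-])CCC1=C(C)CCCC1(C)C | intermediate
6 | methyl (Z)‑3‑[(diethoxyphosphoryl)oxy]‑5‑(2,6,6‑trimethylcyclohex‑1‑en‑1‑yl)pent‑2‑enoate | COC(=O)/C=C(\OP(=O)(OCC)OCC)CCC1=C(C)CCCC1(C)C | intermediate
7 | methyl (E)‑3‑methyl‑5‑(2,6,6‑trimethylcyclohex‑1‑en‑1‑yl)pent‑2‑enoate | COC(=O)/C=C(\C)CCC1=C(C)CCCC1(C)C | intermediate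
8 | sodium (E)‑3‑methyl‑5‑(2,6,6‑trimethylcyclohex‑1‑en‑1‑yl)pent‑2‑enoate | [Na+].[O-]C(=O)/C=C(\C)CCC1=C(C)CCCC1(C)C | intermediate
9 | (E)‑3‑methyl‑5‑(2,6,6‑trimethylcyclohex‑1‑en‑1‑yl)pent‑2‑enoic acid | OC(=O)/C=C(\C)CCC1=C(C)CCCC1(C)C | intermediate
10 | (S)‑(2,2‑dimethyl‑1,3‑dioxolan‑4‑yl)methanol ((S)‑solketal) | CC1(C)OC[C@H](CO)O1 | starting material
11 | sodium alkoxide of (S)‑solketal | [Na+].CC1(C)OC[C@H](C[O-])O1 | intermediate
12 | (S)‑4‑{[(4‑methoxybenzyl)oxy]methyl}‑2,2‑dimethyl‑1,3‑dioxolane | COc1ccc(COC[C@H]2COC(C)(C)O2)cc1 | intermediate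
13 | (R)‑3‑[(4‑methoxybenzyl)oxy]propane‑1,2‑diol (3‑O‑PMB‑sn‑glycerol) | COc1ccc(COC[C@H](O)CO)cc1 | intermediate
14 | (S)‑2‑hydroxy‑3‑[(4‑methoxybenzyl)oxy]propyl acetate (1‑O‑acetyl‑3‑O‑PMB‑sn‑glycerol) | COc1ccc(COC[C@H](O)COC(C)=O)cc1 | intermediate
15 | (S)‑1‑acetoxy‑3‑[(4‑methoxybenzyl)oxy]propan‑2‑yl (E)‑3‑methyl‑5‑(2,6,6‑trimethylcyclohex‑1‑en‑1‑yl)pent‑2‑enoate | CC(=O)OC[C@H](COCc1ccc(OC)cc1)OC(=O)/C=C(\C)CCC1=C(C)CCCC1(C)C | intermediate
16 | (S)‑1‑acetoxy‑3‑hydroxypropan‑2‑yl (E)‑3‑methyl‑5‑(2,6,6‑trimethylcyclohex‑1‑en‑1‑yl)pent‑2‑enoate | CC(=O)OC[C@H](CO)OC(=O)/C=C(\C)CCC1=C(C)CCCC1(C)C | target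

## Step count and risks

Total steps: 9 (acid branch 4 steps, glycerol branch 3 steps, 2 steps after coupling).
Longest linear sequence: 6 steps (1 → 4 → 6 → 7 → 9 → 15 → 16).

**Step 3 (cuprate methylation).** The cuprate is thermally fragile, and warming risks E/Z leakage or a second methyl addition. The fallback sets out from 4 and comes back at 7, replacing the stoichiometric cuprate by a catalytic cross‑coupling. NaH then Tf2O in Et2O at −78 °C on 4 gives methyl (Z)‑3‑{[(trifluoromethyl)sulfonyl]oxy}‑5‑(2,6,6‑trimethylcyclohex‑1‑en‑1‑yl)pent‑2‑enoate F1. Negishi methylation with MeZnCl and the zerovalent palladium catalyst Pd(PPh3)4 in THF at rt then gives 7 with retention of geometry.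

**Step 8 (esterification).** The conjugated, β,β‑disubstituted acid acylates slowly, so DMAP‑mediated 1→2 acetyl migration in 14 can compete, and the activated acyl may scramble E/Z or deconjugate. The fallback sets out from 13 and comes back at 15, installing the migration‑prone acetate only after the hindered ester. TBSCl/imidazole at 0 °C on 13 gives (S)‑1‑[(tert‑butyldimethylsilyl)oxy]‑3‑[(4‑methoxybenzyl)oxy]propan‑2‑ol F2. EDC·HCl/DMAP with 9 gives (S)‑1‑[(tert‑butyldimethylsilyl)oxy]‑3‑[(4‑methoxybenzyl)oxy]propan‑2‑yl (E)‑3‑methyl‑5‑(2,6,6‑trimethylcyclohex‑1‑en‑1‑yl)pent‑2‑enoate F3. HF·pyridine at 0 °C gives (R)‑1‑hydroxy‑3‑[(4‑methoxybenzyl)oxy]propan‑2‑yl (E)‑3‑methyl‑5‑(2,6,6‑trimethylcyclohex‑1‑en‑1‑yl)pent‑2‑enoate F4. This is acetylated at once with Ac2O/pyridine at 0 °C to give 15.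

**Step 9 (PMB removal).** The liberated 1,2‑diacyl‑sn‑glycerol can suffer 2→3 acyl migration, and DDQ may attack the electron‑rich tetrasubstituted ring alkene. The fallback sets out from 10 and comes back at 16, replacing the oxidatively removed ether by a silyl ether cleaved with acidic fluoride. TBDPSCl/imidazole on 10 gives tert‑butyl{[(R)‑2,2‑dimethyl‑1,3‑dioxolan‑4‑yl]methoxy}diphenylsilane F5. Aqueous AcOH then gives (R)‑3‑[(tert‑butyldiphenylsilyl)oxy]propane‑1,2‑diol F6. AcCl/collidine at −78 °C gives (R)‑3‑[(tert‑butyldiphenylsilyl)oxy]‑2‑hydroxypropyl acetate F7. EDC·HCl/DMAP with acid 9 gives (R)‑1‑acetoxy‑3‑[(tert‑butyldiphenylsilyl)oxy]propan‑2‑yl (E)‑3‑methyl‑5‑(2,6,6‑trimethylcyclohex‑1‑en‑1‑yl)pent‑2‑enoate F8. HF·pyridine in THF/pyridine at 0 °C → rt then gives 16 without oxidant or basic fluoride.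

## Further compounds

F1 | step 3 | methyl (Z)‑3‑{[(trifluoromethyl)sulfonyl]oxy}‑5‑(2,6,6‑trimethylcyclohex‑1‑en‑1‑yl)pent‑2‑enoate | COC(=O)/C=C(\OS(=O)(=O)C(F)(F)F)CCC1=C(C)CCCC1(C)C
F2 | step 8 | (S)‑1‑[(tert‑butyldimethylsilyl)oxy]‑3‑[(4‑methoxybenzyl)oxy]propan‑2‑ol | COc1ccc(COC[C@H](O)CO[Si](C)(C)C(C)(C)C)cc1
F3 | step 8 | (S)‑1‑[(tert‑butyldimethylsilyl)oxy]‑3‑[(4‑methoxybenzyl)oxy]propan‑2‑yl (E)‑3‑methyl‑5‑(2,6,6‑trimethylcyclohex‑1‑en‑1‑yl)pent‑2‑enoate | COc1ccc(COC[C@@H](CO[Si](C)(C)C(C)(C)C)OC(=O)/C=C(\C)CCC2=C(C)CCCC2(C)C)cc1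
F4 | step 8 | (R)‑1‑hydroxy‑3‑[(4‑methoxybenzyl)oxy]propan‑2‑yl (E)‑3‑methyl‑5‑(2,6,6‑trimethylcyclohex‑1‑en‑1‑yl)pent‑2‑enoate | COc1ccc(COC[C@@H](CO)OC(=O)/C=C(\C)CCC2=C(C)CCCC2(C)C)cc1
F5 | step 9 | tert‑butyl{[(R)‑2,2‑dimethyl‑1,3‑dioxolan‑4‑yl]methoxy}diphenylsilane | CC1(C)OC[C@H](CO[Si](c2ccccc2)(c2ccccc2)C(C)(C)C)O1
F6 | step 9 | (R)‑3‑[(tert‑butyldiphenylsilyl)oxy]propane‑1,2‑diol | OC[C@H](CO[Si](c1ccccc1)(c1ccccc1)C(C)(C)C)O
F7 | step 9 | (R)‑3‑[(tert‑butyldiphenylsilyl)oxy]‑2‑hydroxypropyl acetate | CC(=O)OC[C@H](CO[Si](c1ccccc1)(c1ccccc1)C(C)(C)C)O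
F8 | step 9 | (R)‑1‑acetoxy‑3‑[(tert‑butyldiphenylsilyl)oxy]propan‑2‑yl (E)‑3‑methyl‑5‑(2,6,6‑trimethylcyclohex‑1‑en‑1‑yl)pent‑2‑enoate | CC(=O)OC[C@H](CO[Si](c1ccccc1)(c1ccccc1)C(C)(C)C)OC(=O)/C=C(\C)CCC1=C(C)CCCC1(C)C
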